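**Retrosynthetic overview**
- Last come desilylation, C10 angeloylation, C10 ketone reduction and C6 aroylation of a bicyclic dihydroxy enone (4,6-dihydroxydauc-8-en-10-one).
- The seven-membered ring is closed second and last, by ring-closing metathesis at C8=C9 between a vinyl ketone on C1 and a methallyl arm on C6.
- The vinyl ketone comes from a methyl ketone masked as a 1-silylvinyl group; the C6 carbinol from reagent-controlled methallylboration of a C5 aldehyde; the C4 carbinol from isopropyl addition to the ring ketone.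
- The five-membered ring is present from the start (3-methylcyclopent-2-enone): asymmetric conjugate addition sets C1, trapping of the resulting enolate sets C5.
- Three side branches (silyl-protected aroyl chloride, angelic mixed anhydride, chiral methallylborane) feed the main line.

Convention: core carbons carry daucane labels (C1 ring-fusion C with CH3; C2, C3 ring CH2; C4 C(OH)iPr; C5 ring-fusion CH; C6 CH–O-aroyl; C7 CH2; C8 =C(CH3); C9 =CH; C10 CH–O-angeloyl); the target is (1S,4R,5S,6S,10S).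

**Step 1**
Reactants: 1 3-methylcyclopent-2-en-1-one; 2 ethynyl(trimethyl)silane
Product: 5 (S)-trimethyl({3-methyl-3-[1-(trimethylsilyl)ethenyl]cyclopent-1-en-1-yl}oxy)silane, via vinylalane 3 (not isolated), via aluminium enolate 4 (not isolated)
Conditions: 2, iBu2AlH, hexanes/THF, 55 °C; then 1, Cu(OTf)2 (5 mol%), chiral N-aryl-N′-(2-sulfonatoaryl)-4,5-diphenylimidazolinium zwitterion (NHC precursor, 6 mol%, antipode giving the S centre), THF, −78 → −15 °C; then TMSOTf, −78 → 0 °C
Reagents that add atoms: trimethylsilyl trifluoromethanesulfonate, C[Si](C)(C)OS(=O)(=O)C(F)(F)F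
Why: Hydroalumination places aluminium on the silicon-bearing carbon, the copper–NHC-catalysed asymmetric conjugate addition of this alkenylalane creates the quaternary C1 (S), and O-silylation fixes the enolate regiochemistry at C4–C5.

**Step 2**
Reactants: 5 (S)-trimethyl({3-methyl-3-[1-(trimethylsilyl)ethenyl]cyclopent-1-en-1-yl}oxy)silane
Product: 6 (2S,3S)-2-(dimethoxymethyl)-3-methyl-3-[1-(trimethylsilyl)ethenyl]cyclopentan-1-one
Conditions: HC(OMe)3, TMSOTf (5 mol%), CH2Cl2, −78 °C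
Reagents that add atoms: trimethyl orthoformate, COC(OC)OC
Why: In this Mukaiyama-type aldol with an orthoester, the dimethoxycarbenium ion attacks C5 anti to the bulky 1-silylvinyl group, so C6 ends trans to C10 and cis to the C1 methyl, which is also the more stable arrangement.

**Step 3**
Reactants: 6 (2S,3S)-2-(dimethoxymethyl)-3-methyl-3-[1-(trimethylsilyl)ethenyl]cyclopentan-1-one
Product: 7 (1R,2R,3S)-2-(dimethoxymethyl)-3-methyl-1-(propan-2-yl)-3-[1-(trimethylsilyl)ethenyl]cyclopentan-1-ol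
Conditions: iPrMgCl, LaCl3·2LiCl (30 mol%), THF, 0 °C; then H2O
Reagents that add atoms: isopropylmagnesium chloride, CC(C)[Mg]Cl
Why: In this lanthanum-promoted Grignard addition (no enolisation or reduction), isopropyl enters anti to the adjacent dimethoxymethyl group and the flanking methyl, so the new hydroxyl is cis to C6 (the 4R centre of the target).

**Step 4**
Reactants: 7 (1R,2R,3S)-2-(dimethoxymethyl)-3-methyl-1-(propan-2-yl)-3-[1-(trimethylsilyl)ethenyl]cyclopentan-1-ol
Product: 9 (1R,2S,5R)-2-acetyl-5-hydroxy-2-methyl-5-(propan-2-yl)cyclopentane-1-carbaldehyde, via epoxysilane 8 (not isolated)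
Conditions: mCPBA, CH2Cl2, 0 → 23 °C; then 1 M H2SO4, THF, 23 °C; used at once
Reagents that add atoms: 3-chloroperoxybenzoic acid, OOC(=O)c1cccc(Cl)c1; water, O
Why: Prilezhaev epoxidation of the only alkene and acid-induced opening with loss of silicon (Peterson-type) unmask the methyl ketone while the same acid hydrolyses the acetal; no stereocentre is touched and the trans geometry rules out hemiketals.

**Step 5**
Reactants: 10 (−)-B-methoxydiisopinocampheylborane; 11 (2-methylprop-2-en-1-yl)magnesium chloride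
Product: 12 (−)-B-(2-methylprop-2-en-1-yl)diisopinocampheylborane
Conditions: Et2O, −78 → 23 °C; filtered from magnesium salts under argon
Reagents that add atoms: none
Why: Transmetallation of the Grignard reagent onto boron gives Brown's salt-free methallylborane, the chiral controller for step 6.

**Step 6**
Reactants: 9 (1R,2S,5R)-2-acetyl-5-hydroxy-2-methyl-5-(propan-2-yl)cyclopentane-1-carbaldehyde; 12 (−)-B-(2-methylprop-2-en-1-yl)diisopinocampheylborane
Product: 14 1-[(1S,2S,3R)-3-hydroxy-2-[(1S)-1-hydroxy-3-methylbut-3-en-1-yl]-1-methyl-3-(propan-2-yl)cyclopentyl]ethan-1-one, via borinate 13 (not isolated)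
Conditions: 12 (1.5 equiv), Et2O, −78 °C; then NaOH, H2O2, 0 °C
Reagents that add atoms: none
Why: Brown asymmetric methallylboration through a chair transition state: the borane from (+)-α-pinene attacks the Si face of the aldehyde (reagent control) to give the 6S carbinol, and the methyl ketone is left alone.

**Step 7**
Reactants: 14 1-[(1S,2S,3R)-3-hydroxy-2-[(1S)-1-hydroxy-3-methylbut-3-en-1-yl]-1-methyl-3-(propan-2-yl)cyclopentyl]ethan-1-one
Product: 17 1-[(1S,2S,3R)-3-hydroxy-2-[(1S)-1-hydroxy-3-methylbut-3-en-1-yl]-1-methyl-3-(propan-2-yl)cyclopentyl]prop-2-en-1-one, via Mannich base 15 (not isolated), via ammonium iodide 16 (not isolated)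
Conditions: LiHMDS (3.2 equiv), THF, −78 °C; CH2=NMe2+ I−, −78 → 0 °C; aqueous work-up; then MeI, CH2Cl2, 23 °C; then DBU, 23 °C
Reagents that add atoms: N,N-dimethylmethyleneiminium iodide (Eschenmoser's salt), C=[N+](C)C.[I-]
Why: Mannich reaction of the only possible ketone enolate (C9) followed by Hofmann-type elimination of the quaternised amine gives the vinyl ketone; no stereocentre is involved.

**Step 8**
Reactants: 17 1-[(1S,2S,3R)-3-hydroxy-2-[(1S)-1-hydroxy-3-methylbut-3-en-1-yl]-1-methyl-3-(propan-2-yl)cyclopentyl]prop-2-en-1-one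
Product: 18 (1S,4R,5S,6S)-4,6-dihydroxydauc-8-en-10-one
Conditions: second-generation Hoveyda–Grubbs catalyst RuCl2(=CH-C6H4-2-OiPr)(H2IMes) (10 mol%), toluene (0.005 M), 80 °C
Reagents that add atoms: none
Why: Ring-closing metathesis between the enone and the 1,1-disubstituted alkene closes the seven-membered ring as the trisubstituted C8=C9 enone with loss of ethene; high dilution suppresses dimers.

**Step 9**
Reactants: 19 4-hydroxybenzoic acid
Product: 20 tert-butyldimethylsilyl 4-[(tert-butyldimethylsilyl)oxy]benzoate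
Conditions: TBSCl (2.2 equiv), imidazole, DMF, 23 °C
Reagents that add atoms: tert-butyl(chloro)dimethylsilane, CC(C)(C)[Si](C)(C)Cl
Why: Exhaustive silylation masks the phenol that would otherwise compete in the later acylations.

**Step 10**
Reactants: 20 tert-butyldimethylsilyl 4-[(tert-butyldimethylsilyl)oxy]benzoate
Product: 21 4-[(tert-butyldimethylsilyl)oxy]benzoic acid
Conditions: AcOH/THF/H2O (3:1:1), 23 °C
Reagents that add atoms: none
Why: The silyl ester hydrolyses far faster than the aryl silyl ether, so the acid is released selectively.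

**Step 11**
Reactants: 21 4-[(tert-butyldimethylsilyl)oxy]benzoic acid
Product: 22 4-[(tert-butyldimethylsilyl)oxy]benzoyl chloride
Conditions: (COCl)2, DMF (cat.), CH2Cl2, 0 → 23 °C
Reagents that add atoms: oxalyl chloride, ClC(=O)C(Cl)=O
Why: Vilsmeier-catalysed acid chloride formation gives an acyl donor reactive enough for the hindered C6 hydroxyl.

**Step 12**
Reactants: 18 (1S,4R,5S,6S)-4,6-dihydroxydauc-8-en-10-one; 22 4-[(tert-butyldimethylsilyl)oxy]benzoyl chloride
Product: 23 (1S,4R,5S,6S)-4-hydroxy-10-oxodauc-8-en-6-yl 4-[(tert-butyldimethylsilyl)oxy]benzoate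
Conditions: pyridine, DMAP (cat.), CH2Cl2, 0 → 23 °C
Reagents that add atoms: none
Why: In this DMAP-catalysed acylation only the secondary C6 hydroxyl reacts; the tertiary C4 hydroxyl is inert and C6 keeps its configuration.

**Step 13**
Reactants: 23 (1S,4R,5S,6S)-4-hydroxy-10-oxodauc-8-en-6-yl 4-[(tert-butyldimethylsilyl)oxy]benzoate
Product: 24 (1S,4R,5S,6S,10S)-4,10-dihydroxydauc-8-en-6-yl 4-[(tert-butyldimethylsilyl)oxy]benzoate
Conditions: NaBH4, CeCl3·7H2O, MeOH, −78 °C
Reagents that add atoms: none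
Why: Luche 1,2-reduction: hydride reaches C10 from the face opposite the adjacent angular methyl (as with 17-keto steroids), so the new hydroxyl is cis to that methyl (10S).

**Step 14**
Reactants: 25 (Z)-2-bromobut-2-ene
Product: 27 angelic acid (2Z)-2-methylbut-2-enoic acid, via (E)-but-2-en-2-yllithium 26 (not isolated)
Conditions: t-BuLi (2.0 equiv), THF/Et2O/pentane, −78 °C; then CO2, −78 → 0 °C; then 1 M HCl
Reagents that add atoms: carbon dioxide, O=C=O
Why: Bromine–lithium exchange and carboxylation both proceed with retention of alkene geometry, giving the Z acid.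

**Step 15**
Reactants: 27 angelic acid (2Z)-2-methylbut-2-enoic acid
Product: 28 (2Z)-2-methylbut-2-enoic 2,4,6-trichlorobenzoic anhydride
Conditions: 2,4,6-trichlorobenzoyl chloride, Et3N, toluene, 23 °C; filtered, used as solution
Reagents that add atoms: 2,4,6-trichlorobenzoyl chloride, O=C(Cl)c1c(Cl)cc(Cl)cc1Cl
Why: Yamaguchi mixed anhydride formation activates the acid without touching its double bond.

**Step 16**
Reactants: 24 (1S,4R,5S,6S,10S)-4,10-dihydroxydauc-8-en-6-yl 4-[(tert-butyldimethylsilyl)oxy]benzoate; 28 (2Z)-2-methylbut-2-enoic 2,4,6-trichlorobenzoic anhydride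
Product: 29 (1S,4R,5S,6S,10S)-4-hydroxy-10-{[(2Z)-2-methylbut-2-enoyl]oxy}dauc-8-en-6-yl 4-[(tert-butyldimethylsilyl)oxy]benzoate
Conditions: 28 (3 equiv), Et3N (1 equiv), toluene, 80 °C
Reagents that add atoms: none
Why: Yamaguchi esterification without a nucleophilic catalyst: the C10 hydroxyl attacks the unshielded angeloyl carbonyl with retention at C10, and leaving out DMAP avoids Z to E isomerisation to the tiglate.

**Step 17**
Reactants: 29 (1S,4R,5S,6S,10S)-4-hydroxy-10-{[(2Z)-2-methylbut-2-enoyl]oxy}dauc-8-en-6-yl 4-[(tert-butyldimethylsilyl)oxy]benzoate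
Product: 30 (1S,4R,5S,6S,10S)-4-hydroxy-10-{[(2Z)-2-methylbut-2-enoyl]oxy}dauc-8-en-6-yl 4-hydroxybenzoate (CNP0273650.10)
Conditions: TBAF, AcOH, THF, 0 °C
Reagents that add atoms: none
Why: Buffered fluoride cleaves only the aryl silyl ether; both esters, the angelate geometry and all stereocentres are untouched.

**Compound list**
1 | 3-methylcyclopent-2-en-1-one | CC1=CC(=O)CC1 | starting material
2 | ethynyl(trimethyl)silane | C#C[Si](C)(C)C | starting material
3 | bis(2-methylpropyl)[1-(trimethylsilyl)ethenyl]aluminium (vinylalane) | C=C([Si](C)(C)C)[Al](CC(C)C)CC(C)C | intermediate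
4 | bis(2-methylpropyl)aluminium (S)-3-methyl-3-[1-(trimethylsilyl)ethenyl]cyclopent-1-en-1-olate (aluminium enolate) | C[C@]1(C=C(O[Al](CC(C)C)CC(C)C)CC1)C(=C)[Si](C)(C)C | intermediate
5 | (S)-trimethyl({3-methyl-3-[1-(trimethylsilyl)ethenyl]cyclopent-1-en-1-yl}oxy)silane | C[C@]1(C=C(O[Si](C)(C)C)CC1)C(=C)[Si](C)(C)C | intermediate
6 | (2S,3S)-2-(dimethoxymethyl)-3-methyl-3-[1-(trimethylsilyl)ethenyl]cyclopentan-1-one | O=C1CC[C@](C)(C(=C)[Si](C)(C)C)[C@H]1C(OC)OC | intermediate
7 | (1R,2R,3S)-2-(dimethoxymethyl)-3-methyl-1-(propan-2-yl)-3-[1-(trimethylsilyl)ethenyl]cyclopentan-1-ol | CC(C)[C@]1(O)CC[C@](C)(C(=C)[Si](C)(C)C)[C@H]1C(OC)OC | intermediate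
8 | (1R,2R,3S)-2-(dimethoxymethyl)-3-methyl-1-(propan-2-yl)-3-[2-(trimethylsilyl)oxiran-2-yl]cyclopentan-1-ol (epoxysilane, both oxirane epimers) | CC(C)[C@]1(O)CC[C@](C)(C2(CO2)[Si](C)(C)C)[C@H]1C(OC)OC | intermediate
9 | (1R,2S,5R)-2-acetyl-5-hydroxy-2-methyl-5-(propan-2-yl)cyclopentane-1-carbaldehyde | CC(C)[C@]1(O)CC[C@](C)(C(C)=O)[C@H]1C=O | intermediate
10 | (−)-B-methoxydiisopinocampheylborane, methyl bis[(1R,2S,3R,5R)-2,6,6-trimethylbicyclo[3.1.1]heptan-3-yl]borinate | COB([C@@H]1C[C@@H]2C[C@H]([C@H]1C)C2(C)C)[C@@H]1C[C@@H]2C[C@H]([C@H]1C)C2(C)C | starting material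
11 | (2-methylprop-2-en-1-yl)magnesium chloride | CC(=C)C[Mg]Cl | starting material
12 | (−)-B-(2-methylprop-2-en-1-yl)diisopinocampheylborane | CC(=C)CB([C@@H]1C[C@@H]2C[C@H]([C@H]1C)C2(C)C)[C@@H]1C[C@@H]2C[C@H]([C@H]1C)C2(C)C | intermediate
13 | O-diisopinocampheylboryl derivative of 14 at the C6 oxygen (borinate) | CC(=C)C[C@H](OB([C@@H]2C[C@@H]3C[C@H]([C@H]2C)C3(C)C)[C@@H]2C[C@@H]3C[C@H]([C@H]2C)C3(C)C)[C@@H]1[C@@](C)(C(C)=O)CC[C@@]1(O)C(C)C | intermediate
14 | 1-[(1S,2S,3R)-3-hydroxy-2-[(1S)-1-hydroxy-3-methylbut-3-en-1-yl]-1-methyl-3-(propan-2-yl)cyclopentyl]ethan-1-one | CC(=C)C[C@H](O)[C@@H]1[C@@](C)(C(C)=O)CC[C@@]1(O)C(C)C | intermediate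
15 | 3-(dimethylamino)-1-[(1S,2S,3R)-3-hydroxy-2-[(1S)-1-hydroxy-3-methylbut-3-en-1-yl]-1-methyl-3-(propan-2-yl)cyclopentyl]propan-1-one (Mannich base) | CC(=C)C[C@H](O)[C@@H]1[C@@](C)(C(=O)CCN(C)C)CC[C@@]1(O)C(C)C | intermediate
16 | 3-[(1S,2S,3R)-3-hydroxy-2-[(1S)-1-hydroxy-3-methylbut-3-en-1-yl]-1-methyl-3-(propan-2-yl)cyclopentyl]-N,N,N-trimethyl-3-oxopropan-1-aminium iodide | CC(=C)C[C@H](O)[C@@H]1[C@@](C)(C(=O)CC[N+](C)(C)C)CC[C@@]1(O)C(C)C.[I-] | intermediate
17 | 1-[(1S,2S,3R)-3-hydroxy-2-[(1S)-1-hydroxy-3-methylbut-3-en-1-yl]-1-methyl-3-(propan-2-yl)cyclopentyl]prop-2-en-1-one | CC(=C)C[C@H](O)[C@@H]1[C@@](C)(C(=O)C=C)CC[C@@]1(O)C(C)C | intermediate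
18 | (1S,4R,5S,6S)-4,6-dihydroxydauc-8-en-10-one | O=C1C=C(C)C[C@H](O)[C@@H]2[C@]1(C)CC[C@@]2(O)C(C)C | intermediate
19 | 4-hydroxybenzoic acid | OC(=O)c1ccc(O)cc1 | starting material
20 | tert-butyldimethylsilyl 4-[(tert-butyldimethylsilyl)oxy]benzoate | CC(C)(C)[Si](C)(C)Oc1ccc(cc1)C(=O)O[Si](C)(C)C(C)(C)C | intermediate
21 | 4-[(tert-butyldimethylsilyl)oxy]benzoic acid | CC(C)(C)[Si](C)(C)Oc1ccc(cc1)C(O)=O | intermediate
22 | 4-[(tert-butyldimethylsilyl)oxy]benzoyl chloride | CC(C)(C)[Si](C)(C)Oc1ccc(cc1)C(Cl)=O | intermediate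
23 | (1S,4R,5S,6S)-4-hydroxy-10-oxodauc-8-en-6-yl 4-[(tert-butyldimethylsilyl)oxy]benzoate | O=C1C=C(C)C[C@H](OC(=O)c3ccc(O[Si](C)(C)C(C)(C)C)cc3)[C@@H]2[C@]1(C)CC[C@@]2(O)C(C)C | intermediate
24 | (1S,4R,5S,6S,10S)-4,10-dihydroxydauc-8-en-6-yl 4-[(tert-butyldimethylsilyl)oxy]benzoate | O[C@H]1C=C(C)C[C@H](OC(=O)c3ccc(O[Si](C)(C)C(C)(C)C)cc3)[C@@H]2[C@]1(C)CC[C@@]2(O)C(C)C | intermediate
25 | (Z)-2-bromobut-2-ene | C/C=C(/C)Br | starting material
26 | (E)-but-2-en-2-yllithium | C/C=C(/C)[Li] | intermediate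
27 | angelic acid, (2Z)-2-methylbut-2-enoic acid | C/C=C(/C)C(=O)O | intermediate
28 | (2Z)-2-methylbut-2-enoic 2,4,6-trichlorobenzoic anhydride | C/C=C(/C)C(=O)OC(=O)c1c(Cl)cc(Cl)cc1Cl | intermediate
29 | (1S,4R,5S,6S,10S)-4-hydroxy-10-{[(2Z)-2-methylbut-2-enoyl]oxy}dauc-8-en-6-yl 4-[(tert-butyldimethylsilyl)oxy]benzoate | C/C=C(/C)C(=O)O[C@H]1C=C(C)C[C@H](OC(=O)c3ccc(O[Si](C)(C)C(C)(C)C)cc3)[C@@H]2[C@]1(C)CC[C@@]2(O)C(C)C | intermediate
30 | (1S,4R,5S,6S,10S)-4-hydroxy-10-{[(2Z)-2-methylbut-2-enoyl]oxy}dauc-8-en-6-yl 4-hydroxybenzoate (CNP0273650.10) | C/C=C(/C)C(=O)O[C@H]1C=C(C)C[C@H](OC(=O)c2ccc(O)cc2)[C@@H]2[C@]1(C)CC[C@@]2(O)C(C)C | target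

**Totals**
Total step count: 17. Longest linear sequence: 11 steps (1, 2, 3, 4, 6, 7, 8, 12, 13, 16, 17); the side branches are steps 5, 9–11 and 14–15.

**Steps most likely to fail, with fallbacks**

Step 1 is the least precedented: the asymmetric addition of the silylvinylalane to a cyclopentenone and the O-silylation of the aluminium enolate are extrapolated from closely related published cases. The fallback gives up catalytic asymmetric induction for a racemic synthesis plus resolution. It sets out from 1: [1-(trimethylsilyl)ethenyl]magnesium bromide, CuBr·SMe2 (10 mol%) and TMSCl in THF at −78 °C give racemic enol silane, that is 5 together with its mirror image (R)-trimethyl({3-methyl-3-[1-(trimethylsilyl)ethenyl]cyclopent-1-en-1-yl}oxy)silane F1. The conditions of step 2 turn this into 6 together with its enantiomer (2R,3R)-2-(dimethoxymethyl)-3-methyl-3-[1-(trimethylsilyl)ethenyl]cyclopentan-1-one F2. Preparative chromatography on a cellulose tris(3,5-dimethylphenylcarbamate) phase separates the two, and the fallback comes back to the route at 6.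

Step 8 may be slow because both alkenes are poor partners (an electron-poor enone and a 1,1-disubstituted alkene). The fallback moves the metathesis to the allylic-alcohol oxidation level. It sets out from 17: NaBH4 and CeCl3·7H2O in MeOH at −78 °C give 1-[(1S,2S,3R)-3-hydroxy-2-[(1S)-1-hydroxy-3-methylbut-3-en-1-yl]-1-methyl-3-(propan-2-yl)cyclopentyl]prop-2-en-1-ol F3 as both carbinol epimers. Its free allylic hydroxyl speeds ring closure with second-generation Grubbs catalyst RuCl2(=CHPh)(PCy3)(H2IMes) in CH2Cl2 at 40 °C to (1S,4R,5S,6S)-dauc-8-ene-4,6,10-triol F4, again as both C10 epimers. MnO2 in CH2Cl2 oxidises only the allylic hydroxyl of both epimers, and the fallback comes back at 18.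

Step 16 acylates a hindered secondary hydroxyl next to a quaternary carbon with an acid that isomerises easily to the tiglate. The fallback builds the Z double bond on the ester instead of delivering it intact. It sets out from 24: 2-[bis(2,2,2-trifluoroethoxy)phosphoryl]propanoic acid, EDC·HCl and DMAP in CH2Cl2 (forcing conditions are harmless here) give (1S,4R,5S,6S,10S)-10-({2-[bis(2,2,2-trifluoroethoxy)phosphoryl]propanoyl}oxy)-4-hydroxydauc-8-en-6-yl 4-[(tert-butyldimethylsilyl)oxy]benzoate F5 as both epimers at the phosphorus-bearing carbon. Still–Gennari olefination (KHMDS 2.1 equiv, 18-crown-6, THF, −78 °C, then acetaldehyde) makes the Z-trisubstituted enoate, and the fallback comes back at 29.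

**Further compounds**
F1 | step 1 | (R)-trimethyl({3-methyl-3-[1-(trimethylsilyl)ethenyl]cyclopent-1-en-1-yl}oxy)silane | C[C@@]1(C=C(O[Si](C)(C)C)CC1)C(=C)[Si](C)(C)C
F2 | step 1 | (2R,3R)-2-(dimethoxymethyl)-3-methyl-3-[1-(trimethylsilyl)ethenyl]cyclopentan-1-one | O=C1CC[C@@](C)(C(=C)[Si](C)(C)C)[C@@H]1C(OC)OC
F3 | step 8 | 1-[(1S,2S,3R)-3-hydroxy-2-[(1S)-1-hydroxy-3-methylbut-3-en-1-yl]-1-methyl-3-(propan-2-yl)cyclopentyl]prop-2-en-1-ol (both carbinol epimers) | CC(=C)C[C@H](O)[C@@H]1[C@@](C)(C(O)C=C)CC[C@@]1(O)C(C)C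
F4 | step 8 | (1S,4R,5S,6S)-dauc-8-ene-4,6,10-triol (both C10 epimers) | OC1C=C(C)C[C@H](O)[C@@H]2[C@]1(C)CC[C@@]2(O)C(C)C
F5 | step 16 | (1S,4R,5S,6S,10S)-10-({2-[bis(2,2,2-trifluoroethoxy)phosphoryl]propanoyl}oxy)-4-hydroxydauc-8-en-6-yl 4-[(tert-butyldimethylsilyl)oxy]benzoate (both epimers at the phosphorus-bearing carbon) | CC(P(=O)(OCC(F)(F)F)OCC(F)(F)F)C(=O)O[C@H]1C=C(C)C[C@H](OC(=O)c3ccc(O[Si](C)(C)C(C)(C)C)cc3)[C@@H]2[C@]1(C)CC[C@@]2(O)C(C)C
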